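**Retrosynthetic overview**
Ring numbering used throughout: C1 (CH–OAc), C2=C3(CH3) (Z), C4 (CH–O2CAr), C5, C6=C7(CH3) (E), C8, C9, C10, C11 (C(CH3)2). The single ring, the 11-membered carbocycle, is formed last among the C–C bonds, by closing C9–C10.
C9–C10 is made in one operation from an acyclic iodo-triene: 9-BBN hydroboration of the terminal diene C9=C8–C7=C6, then nickel-catalysed alkyl–alkyl Suzuki–Miyaura macrocyclisation onto the C10 iodide.
Enabling feature: C11 is quaternary, so C10 is a neopentyl carbon with no β-hydrogen (no E2, no β-hydride elimination), and C9 is the only unhindered olefin terminus; the Z-C2=C3 turn, the E-C6=C7 olefin and the gem-dimethyl group at C11 fold the chain.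
Acyclic chain: C4–C5 by catalytic asymmetric vinylogous Mukaiyama aldol (sets C4 and E-C6=C7), C2=C3 by Still–Gennari olefination (Z), C1/C11/C10 with the C1 stereocentre from (S)-pantolactone.
After ring closure: C4 4-acetoxybenzoate, C1 acetate, selective release of the phenol.

Key step: step 14

Assumption: (S)-pantolactone, the trifluoroethyl phosphonate, ethyl tiglate, 4-acetoxybenzoyl chloride and the chiral bisphosphoramide are taken as purchasable, and the (R,R) antipode of that catalyst is taken as the one that attacks the Re face of the aldehyde.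

Step 1
Reactants: 1 (S)-pantolactone
Product: 2 (2S)-3,3-dimethylbutane-1,2,4-triol
Conditions: LiAlH4, THF, 0 °C to reflux; aq. NaOH
Reagents that add atoms: none
Why: Hydride reduction of the lactone (LiAlH4 ester reduction) should open the ring to the triol without touching the carbinol centre that becomes C1.

Step 2
Reactants: 2 triol
Product: 3 [(2S,4S)-2-(4-methoxyphenyl)-5,5-dimethyl-1,3-dioxan-4-yl]methanol
Conditions: 4-MeOC6H4CH(OMe)2, CSA (cat.), CH2Cl2/DMF, rt
Reagents that add atoms: 4-methoxybenzaldehyde dimethyl acetal, COc1ccc(C(OC)OC)cc1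
Why: Thermodynamic transacetalisation should favour the six-membered 1,3-dioxane across the secondary and the neopentyl primary hydroxyl, the new acetal centre being set by equatorial placement of the aryl group (cis to the hydroxymethyl group), which leaves the primary alcohol at the future C2 free.

Step 3
Reactants: 3 dioxanyl methanol
Product: 4 (2S,4S)-2-(4-methoxyphenyl)-5,5-dimethyl-1,3-dioxane-4-carbaldehyde
Conditions: (COCl)2, DMSO, CH2Cl2, −78 °C; Et3N
Reagents that add atoms: none
Why: Swern oxidation should give the α-alkoxy aldehyde at low temperature without epimerising the adjacent centre.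

Step 4
Reactants: 4 aldehyde; 5 ethyl 2-[bis(2,2,2-trifluoroethoxy)phosphoryl]propanoate
Product: 6 ethyl (2Z)-3-[(2S,4R)-2-(4-methoxyphenyl)-5,5-dimethyl-1,3-dioxan-4-yl]-2-methylprop-2-enoate
Conditions: KN(SiMe3)2, 18-crown-6, THF, −78 °C
Reagents that add atoms: none
Why: Still–Gennari olefination with the electron-poor phosphonate under dissociating conditions should give the kinetic (Z)-2-methyl enoate, placing C1 and the ester carbon (future C4) cis as the ring requires.

Step 5
Reactants: 6 (Z)-enoate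
Product: 7 (2Z)-3-[(2S,4R)-2-(4-methoxyphenyl)-5,5-dimethyl-1,3-dioxan-4-yl]-2-methylprop-2-en-1-ol
Conditions: i-Bu2AlH, CH2Cl2, −78 °C; aq. KNaC4H4O6
Reagents that add atoms: none
Why: 1,2-Reduction of the enoate by the aluminium hydride should stop at the allylic alcohol, the acetal not being opened at −78 °C.

Step 6
Reactants: 7 (Z)-allylic alcohol
Product: 8 (2Z)-3-[(2S,4R)-2-(4-methoxyphenyl)-5,5-dimethyl-1,3-dioxan-4-yl]-2-methylprop-2-enal
Conditions: MnO2, CH2Cl2, rt
Reagents that add atoms: none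
Why: Allylic oxidation with MnO2 under neutral heterogeneous conditions should give the (Z)-enal without isomerisation to the E isomer.

Step 7
Reactants: 9 ethyl tiglate
Product: 10 tert-butyl[(1-ethoxy-2-methylbuta-1,3-dien-1-yl)oxy]dimethylsilane
Conditions: LiN(i-Pr)2, DMPU, THF, −78 °C; TBSCl
Reagents that add atoms: tert-butyl(chloro)dimethylsilane, CC(C)(C)[Si](C)(C)Cl
Why: γ-Deprotonation to the lithium dienolate and O-silylation (silyl ketene acetal formation) should give the vinylogous nucleophile, whose ketene-acetal geometry is lost in the next step.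

Step 8
Reactants: 8 (Z)-enal; 10 silyl dienolate
Product: 12 ethyl (2E,5R,6Z)-5-hydroxy-7-[(2S,4R)-2-(4-methoxyphenyl)-5,5-dimethyl-1,3-dioxan-4-yl]-2,6-dimethylhepta-2,6-dienoate, via trichlorosilyl ether 11 (not isolated)
Conditions: SiCl4, (R,R)-pentamethylene-linked bis(N,N′-dimethyl-1,1′-binaphthyl-2,2′-diamine phosphoramide) (5 mol %), i-Pr2NEt (cat.), CH2Cl2, −78 °C; aq. KF/NaHCO3
Reagents that add atoms: none
Why: In this catalytic enantioselective vinylogous Mukaiyama aldol the phosphoramide-bound chlorosilyl cation activates the aldehyde, the dienolate attacks through its γ-carbon to give the E-enoate, and catalyst-controlled Re-face attack sets the (5R) carbinol, which is C4 (R) of the target, independently of the remote C1 centre.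

Step 9
Reactants: 12 hydroxy enoate
Product: 13 ethyl (2E,5R,6Z)-5-[(tert-butyldimethylsilyl)oxy]-7-[(2S,4R)-2-(4-methoxyphenyl)-5,5-dimethyl-1,3-dioxan-4-yl]-2,6-dimethylhepta-2,6-dienoate
Conditions: TBSCl, imidazole, DMF, rt
Reagents that add atoms: tert-butyl(chloro)dimethylsilane, CC(C)(C)[Si](C)(C)Cl
Why: Imidazole-mediated silylation should protect the C4 allylic alcohol without acid that could ionise the acetal.

Step 10
Reactants: 13 silyl ether ester
Product: 15 (2E,5R,6Z,8R)-5-[(tert-butyldimethylsilyl)oxy]-8-[(4-methoxyphenyl)methoxy]-2,6,9,9-tetramethyldeca-2,6-diene-1,10-diol, via acetal allylic alcohol 14 (not isolated)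
Conditions: i-Bu2AlH (excess), CH2Cl2, −78 °C to 0 °C; aq. KNaC4H4O6
Reagents that add atoms: none
Why: Ester reduction at −78 °C should be followed on warming by regioselective reductive opening of the 4-methoxybenzylidene acetal, aluminium coordinating to the less hindered primary oxygen so that the PMB group stays on the C1 oxygen and the C10 hydroxyl is freed.

Step 11
Reactants: 15 diol
Product: 16 (2E,5R,6Z,8R)-5-[(tert-butyldimethylsilyl)oxy]-10-hydroxy-8-[(4-methoxyphenyl)methoxy]-2,6,9,9-tetramethyldeca-2,6-dienal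
Conditions: MnO2, CH2Cl2, rt
Reagents that add atoms: none
Why: MnO2 should oxidise only the allylic primary alcohol (chemoselective allylic oxidation) and leave the neopentyl alcohol untouched.

Step 12
Reactants: 16 hydroxy enal
Product: 17 (2E,5R,6Z,8R)-5-[(tert-butyldimethylsilyl)oxy]-10-iodo-8-[(4-methoxyphenyl)methoxy]-2,6,9,9-tetramethyldeca-2,6-dienal
Conditions: PPh3, I2, imidazole, toluene, 70 °C
Reagents that add atoms: iodine, II
Why: Appel iodination through the alkoxyphosphonium ion should give the neopentyl iodide by a slow but clean SN2 displacement, since neither elimination nor cationic rearrangement is available under these non-ionising conditions.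

Step 13
Reactants: 17 iodo enal
Product: 18 tert-butyl{[(3E,6R,7Z,9R)-11-iodo-9-[(4-methoxyphenyl)methoxy]-3,7,10,10-tetramethylundeca-1,3,7-trien-6-yl]oxy}dimethylsilane
Conditions: Ph3PCH3Br, KOt-Bu, THF, 0 °C; then 17, −78 to 0 °C
Reagents that add atoms: methyltriphenylphosphonium bromide, C[P+](c1ccccc1)(c1ccccc1)c1ccccc1.[Br-]
Why: Wittig methylenation of the enal should give the 1,3-diene with the E-trisubstituted olefin unchanged, the neopentyl iodide being inert to the ylide.

Step 14
Reactants: 18 iodo-triene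
Product: 20 tert-butyl{[(1R,2Z,4R,6E)-1-[(4-methoxyphenyl)methoxy]-3,7,11,11-tetramethylcycloundeca-2,6-dien-4-yl]oxy}dimethylsilane (overview numbering), via B-alkyl-9-BBN borane 19 (not isolated)
Conditions: 9-BBN, THF, 0 °C to rt; then slow addition to NiCl2·glyme (20 mol %), trans-N,N′-dimethylcyclohexane-1,2-diamine (25 mol %), KOt-Bu, i-BuOH, dioxane, rt, 2 mM
Reagents that add atoms: none
Why: Proposed new method: 9-BBN should add anti-Markovnikov to the monosubstituted C8=C9 end of the diene (the trisubstituted C2=C3 and C6=C7 olefins react orders of magnitude more slowly) to give the primary homoallylic borane 19, whose isobutoxide ate complex transmetalates to a diamine-ligated monovalent nickel species; this abstracts iodine from C10, the neopentyl radical recombines at nickel, and the trivalent dialkylnickel reductively eliminates the C9–C10 bond. The closest known reaction type is the intermolecular nickel/diamine-catalysed Suzuki–Miyaura coupling of alkyl-9-BBN reagents with unactivated alkyl halides, together with palladium-catalysed B-alkyl Suzuki macrocyclisations onto alkenyl halides; the intramolecular alkyl–alkyl variant has not been shown. The only ring formed is the 11-membered carbocycle, closed end-to-end as a macrocyclisation in which C9 and C10 both become ring atoms. No stereocentre is created; C1, C4 and both olefin geometries are spectators and are not touched by borane, alkoxide or nickel. The step needs chemoselective hydroboration, secured by C9 being the only unhindered olefin terminus, and ring closure over oligomerisation, secured by slow addition to 2 mM and by the Z-C2=C3 turn, the E-C6=C7 olefin and the gem-dimethyl group at C11 that bring C9 and C10 together. It also needs freedom from elimination, secured by the quaternary C11: C10 carries no β-hydrogen, so neither alkoxide-induced E2 nor β-hydride elimination from the C10–nickel bond is possible, and the radical-type activation avoids the SN2 step that a neopentyl centre would block.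

Step 15
Reactants: 20 protected macrocycle
Product: 21 (1R,2Z,4R,6E)-1-[(4-methoxyphenyl)methoxy]-3,7,11,11-tetramethylcycloundeca-2,6-dien-4-ol (overview numbering)
Conditions: n-Bu4NF, THF, 0 °C to rt
Reagents that add atoms: none
Why: Fluoride-mediated desilylation should free the C4 alcohol while the PMB ether at C1 is stable.

Step 16
Reactants: 21 C4 alcohol; 22 4-acetoxybenzoyl chloride
Product: 23 (1R,2Z,4R,6E)-1-[(4-methoxyphenyl)methoxy]-3,7,11,11-tetramethylcycloundeca-2,6-dien-4-yl 4-acetoxybenzoate (overview numbering)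
Conditions: pyridine, DMAP (cat.), CH2Cl2, 0 °C to rt
Reagents that add atoms: none
Why: Nucleophile-catalysed acylation by the acid chloride should esterify the unhindered secondary allylic alcohol with retention at C4.

Step 17
Reactants: 23 PMB ether ester
Product: 24 (1R,2Z,4R,6E)-1-hydroxy-3,7,11,11-tetramethylcycloundeca-2,6-dien-4-yl 4-acetoxybenzoate (overview numbering)
Conditions: DDQ, CH2Cl2/pH 7 buffer, 0 °C
Reagents that add atoms: none
Why: Oxidative PMB cleavage (hydride abstraction by DDQ to the oxocarbenium ion, then hydrolysis) should free the C1 alcohol without affecting the esters or the trisubstituted olefins.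

Step 18
Reactants: 24 C1 alcohol
Product: 25 (1R,2Z,4R,6E)-1-acetoxy-3,7,11,11-tetramethylcycloundeca-2,6-dien-4-yl 4-acetoxybenzoate (overview numbering)
Conditions: Ac2O, Et3N, DMAP (cat.), CH2Cl2, rt
Reagents that add atoms: acetic anhydride, CC(=O)OC(C)=O
Why: DMAP-catalysed acetylation should acylate the hindered neopentyl-type allylic alcohol with retention at C1.

Step 19
Reactants: 25 aryl acetate
Product: 26 (1R,2Z,4R,6E)-1-acetoxy-3,7,11,11-tetramethylcycloundeca-2,6-dien-4-yl 4-hydroxybenzoate (overview numbering), CNP0246761.3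
Conditions: pyrrolidine (1.1 equiv), CH2Cl2, 0 °C
Reagents that add atoms: none
Why: Chemoselective aminolysis should cleave only the activated aryl acetate, because the hindered allylic acetate at C1 and the alkyl benzoate at C4 are far less electrophilic.

**Compound list**
1 | (S)-pantolactone, (3S)-3-hydroxy-4,4-dimethyloxolan-2-one | O[C@@H]1C(=O)OCC1(C)C | starting material
2 | (2S)-3,3-dimethylbutane-1,2,4-triol | O[C@@H](C(C)(C)CO)CO | intermediate
3 | [(2S,4S)-2-(4-methoxyphenyl)-5,5-dimethyl-1,3-dioxan-4-yl]methanol (aryl and hydroxymethyl cis) | OC[C@H]1O[C@@H](c2ccc(OC)cc2)OCC1(C)C | intermediate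
4 | (2S,4S)-2-(4-methoxyphenyl)-5,5-dimethyl-1,3-dioxane-4-carbaldehyde | O=C[C@H]1O[C@@H](c2ccc(OC)cc2)OCC1(C)C | intermediate
5 | ethyl 2-[bis(2,2,2-trifluoroethoxy)phosphoryl]propanoate | CCOC(=O)C(C)P(=O)(OCC(F)(F)F)OCC(F)(F)F | starting material
6 | ethyl (2Z)-3-[(2S,4R)-2-(4-methoxyphenyl)-5,5-dimethyl-1,3-dioxan-4-yl]-2-methylprop-2-enoate | CCOC(=O)/C(C)=C\[C@H]1O[C@@H](c2ccc(OC)cc2)OCC1(C)C | intermediate
7 | (2Z)-3-[(2S,4R)-2-(4-methoxyphenyl)-5,5-dimethyl-1,3-dioxan-4-yl]-2-methylprop-2-en-1-ol | OC/C(C)=C\[C@H]1O[C@@H](c2ccc(OC)cc2)OCC1(C)C | intermediate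
8 | (2Z)-3-[(2S,4R)-2-(4-methoxyphenyl)-5,5-dimethyl-1,3-dioxan-4-yl]-2-methylprop-2-enal | O=C/C(C)=C\[C@H]1O[C@@H](c2ccc(OC)cc2)OCC1(C)C | intermediate
9 | ethyl tiglate, ethyl (2E)-2-methylbut-2-enoate | C/C=C(\C)C(=O)OCC | starting material
10 | tert-butyl[(1-ethoxy-2-methylbuta-1,3-dien-1-yl)oxy]dimethylsilane (mixture of ketene-acetal geometric isomers) | CCOC(O[Si](C)(C)C(C)(C)C)=C(C)C=C | intermediate
11 | trichlorosilyl ether of 12 | CCOC(=O)/C(C)=C/C[C@@H](O[Si](Cl)(Cl)Cl)/C(C)=C\[C@H]1O[C@@H](c2ccc(OC)cc2)OCC1(C)C | intermediate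
12 | ethyl (2E,5R,6Z)-5-hydroxy-7-[(2S,4R)-2-(4-methoxyphenyl)-5,5-dimethyl-1,3-dioxan-4-yl]-2,6-dimethylhepta-2,6-dienoate | CCOC(=O)/C(C)=C/C[C@@H](O)/C(C)=C\[C@H]1O[C@@H](c2ccc(OC)cc2)OCC1(C)C | intermediate
13 | ethyl (2E,5R,6Z)-5-[(tert-butyldimethylsilyl)oxy]-7-[(2S,4R)-2-(4-methoxyphenyl)-5,5-dimethyl-1,3-dioxan-4-yl]-2,6-dimethylhepta-2,6-dienoate | CCOC(=O)/C(C)=C/C[C@@H](O[Si](C)(C)C(C)(C)C)/C(C)=C\[C@H]1O[C@@H](c2ccc(OC)cc2)OCC1(C)C | intermediate
14 | (2E,5R,6Z)-5-[(tert-butyldimethylsilyl)oxy]-7-[(2S,4R)-2-(4-methoxyphenyl)-5,5-dimethyl-1,3-dioxan-4-yl]-2,6-dimethylhepta-2,6-dien-1-ol | OC/C(C)=C/C[C@@H](O[Si](C)(C)C(C)(C)C)/C(C)=C\[C@H]1O[C@@H](c2ccc(OC)cc2)OCC1(C)C | intermediate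
15 | (2E,5R,6Z,8R)-5-[(tert-butyldimethylsilyl)oxy]-8-[(4-methoxyphenyl)methoxy]-2,6,9,9-tetramethyldeca-2,6-diene-1,10-diol | OC/C(C)=C/C[C@@H](O[Si](C)(C)C(C)(C)C)/C(C)=C\[C@@H](OCc1ccc(OC)cc1)C(C)(C)CO | intermediate
16 | (2E,5R,6Z,8R)-5-[(tert-butyldimethylsilyl)oxy]-10-hydroxy-8-[(4-methoxyphenyl)methoxy]-2,6,9,9-tetramethyldeca-2,6-dienal | O=C/C(C)=C/C[C@@H](O[Si](C)(C)C(C)(C)C)/C(C)=C\[C@@H](OCc1ccc(OC)cc1)C(C)(C)CO | intermediate
17 | (2E,5R,6Z,8R)-5-[(tert-butyldimethylsilyl)oxy]-10-iodo-8-[(4-methoxyphenyl)methoxy]-2,6,9,9-tetramethyldeca-2,6-dienal | O=C/C(C)=C/C[C@@H](O[Si](C)(C)C(C)(C)C)/C(C)=C\[C@@H](OCc1ccc(OC)cc1)C(C)(C)CI | intermediate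
18 | tert-butyl{[(3E,6R,7Z,9R)-11-iodo-9-[(4-methoxyphenyl)methoxy]-3,7,10,10-tetramethylundeca-1,3,7-trien-6-yl]oxy}dimethylsilane | C=C/C(C)=C/C[C@@H](O[Si](C)(C)C(C)(C)C)/C(C)=C\[C@@H](OCc1ccc(OC)cc1)C(C)(C)CI | intermediate
19 | 9-[(3E,6R,7Z,9R)-6-[(tert-butyldimethylsilyl)oxy]-11-iodo-9-[(4-methoxyphenyl)methoxy]-3,7,10,10-tetramethylundeca-3,7-dien-1-yl]-9-borabicyclo[3.3.1]nonane | B1(CC/C(C)=C/C[C@@H](O[Si](C)(C)C(C)(C)C)/C(C)=C\[C@@H](OCc2ccc(OC)cc2)C(C)(C)CI)C3CCCC1CCC3 | intermediate
20 | tert-butyl{[(1R,2Z,4R,6E)-1-[(4-methoxyphenyl)methoxy]-3,7,11,11-tetramethylcycloundeca-2,6-dien-4-yl]oxy}dimethylsilane (overview numbering) | COc1ccc(CO[C@@H]2/C=C(/C)[C@H](O[Si](C)(C)C(C)(C)C)C/C=C(\C)CCCC2(C)C)cc1 | intermediate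
21 | (1R,2Z,4R,6E)-1-[(4-methoxyphenyl)methoxy]-3,7,11,11-tetramethylcycloundeca-2,6-dien-4-ol (overview numbering) | COc1ccc(CO[C@@H]2/C=C(/C)[C@H](O)C/C=C(\C)CCCC2(C)C)cc1 | intermediate
22 | 4-acetoxybenzoyl chloride | CC(=O)Oc1ccc(cc1)C(Cl)=O | starting material
23 | (1R,2Z,4R,6E)-1-[(4-methoxyphenyl)methoxy]-3,7,11,11-tetramethylcycloundeca-2,6-dien-4-yl 4-acetoxybenzoate (overview numbering) | COc1ccc(CO[C@@H]2/C=C(/C)[C@H](OC(=O)c3ccc(OC(C)=O)cc3)C/C=C(\C)CCCC2(C)C)cc1 | intermediate
24 | (1R,2Z,4R,6E)-1-hydroxy-3,7,11,11-tetramethylcycloundeca-2,6-dien-4-yl 4-acetoxybenzoate (overview numbering) | O[C@@H]1/C=C(/C)[C@H](OC(=O)c2ccc(OC(C)=O)cc2)C/C=C(\C)CCCC1(C)C | intermediate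
25 | (1R,2Z,4R,6E)-1-acetoxy-3,7,11,11-tetramethylcycloundeca-2,6-dien-4-yl 4-acetoxybenzoate (overview numbering) | CC(=O)O[C@@H]1/C=C(/C)[C@H](OC(=O)c2ccc(OC(C)=O)cc2)C/C=C(\C)CCCC1(C)C | intermediate
26 | (1R,2Z,4R,6E)-1-acetoxy-3,7,11,11-tetramethylcycloundeca-2,6-dien-4-yl 4-hydroxybenzoate (overview numbering), CNP0246761.3 | CC(=O)O[C@@H]1/C=C(/C)[C@H](OC(=O)c2ccc(O)cc2)C/C=C(\C)CCCC1(C)C | target

**Step count**
Total: 19 steps. Longest linear sequence: 18 steps (1 to 26 through steps 1–6 and 8–19; step 7 prepares the dienolate).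

**Steps most likely to fail**

Step 14 (proposed new method). Oligomerisation by intermolecular coupling may outrun ring closure, β-hydride elimination at the C9–nickel stage may return the diene, or the C10–I bond may simply be reduced. The fallback uses known chemistry, sets out from diol 15 and comes back at 20. Chemoselective allylic chlorination (NCS, Me2S, CH2Cl2, −20 °C) should give the allylic chloride F1. Coupling with vinyltributyltin under zerovalent palladium catalysis (Pd(PPh3)4, THF, 50 °C) should give the skipped triene alcohol F2 with the E-olefin retained. Dess–Martin oxidation should give the neopentyl aldehyde F3, and Wittig methylenation (Ph3P=CH2, THF) the tetraene F4, which carries a vinyl group on the quaternary C11 and an allyl group on C7. Ring-closing metathesis (second-generation Grubbs catalyst, toluene, 80 °C, 1 mM) should close the same C9–C10 bond as an olefin in the cyclic triene F5, whose geometry at C9=C10 is irrelevant. Diimide (TsNHNH2, NaOAc, aq. DME, reflux) should then reduce only this 1,2-disubstituted olefin and return 20.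

Step 8. The silicon Lewis acid may isomerise the (Z)-enal, ionise the benzylidene acetal, or give insufficient facial selectivity at C4. The fallback sets out from enal 8 and comes back at 13. Asymmetric allylboration with (+)-Ipc2B(allyl) (Et2O, −78 °C; NaOH/H2O2), expected to attack the Re face, should give the homoallylic alcohol F6 without any Lewis acid. Silylation (TBSCl, imidazole, DMF) should give the silyl ether F7. E-selective cross-metathesis with ethyl methacrylate (second-generation Hoveyda–Grubbs catalyst, CH2Cl2, 40 °C) should then install the trisubstituted enoate and give 13.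

Step 4. Olefination of the hindered α-alkoxy aldehyde may be slow, with erosion of Z-selectivity and epimerisation of the α-centre under the basic conditions. The fallback sets out from aldehyde 4 and comes back at enal 8, bypassing 6 and 7. Iodo-olefination of the Stork–Zhao type with the ylide from (1-iodoethyl)triphenylphosphonium iodide (NaN(SiMe3)2, THF, −78 °C) should give the (Z)-vinyl iodide F8. Iodine–lithium exchange with retention (t-BuLi, Et2O, −78 °C) and formylation with DMF should then give 8.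

Further compounds
F1 | step 14 | (3R,4Z,6R,8E)-6-[(tert-butyldimethylsilyl)oxy]-10-chloro-3-[(4-methoxyphenyl)methoxy]-2,2,5,9-tetramethyldeca-4,8-dien-1-ol | ClC/C(C)=C/C[C@@H](O[Si](C)(C)C(C)(C)C)/C(C)=C\[C@@H](OCc1ccc(OC)cc1)C(C)(C)CO
F2 | step 14 | (3R,4Z,6R,8E)-6-[(tert-butyldimethylsilyl)oxy]-3-[(4-methoxyphenyl)methoxy]-2,2,5,9-tetramethyldodeca-4,8,11-trien-1-ol | C=CC/C(C)=C/C[C@@H](O[Si](C)(C)C(C)(C)C)/C(C)=C\[C@@H](OCc1ccc(OC)cc1)C(C)(C)CO
F3 | step 14 | (3R,4Z,6R,8E)-6-[(tert-butyldimethylsilyl)oxy]-3-[(4-methoxyphenyl)methoxy]-2,2,5,9-tetramethyldodeca-4,8,11-trienal | C=CC/C(C)=C/C[C@@H](O[Si](C)(C)C(C)(C)C)/C(C)=C\[C@@H](OCc1ccc(OC)cc1)C(C)(C)C=O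
F4 | step 14 | acyclic tetraene for ring-closing metathesis (vinyl on C11, allyl on C7; C1 OPMB, C4 OTBS) | C=CC/C(C)=C/C[C@@H](O[Si](C)(C)C(C)(C)C)/C(C)=C\[C@@H](OCc1ccc(OC)cc1)C(C)(C)C=C
F5 | step 14 | 9,10-didehydro analogue of 20 (cycloundeca-2,6,9-triene, drawn 9E) | COc1ccc(CO[C@@H]2/C=C(/C)[C@H](O[Si](C)(C)C(C)(C)C)C/C=C(\C)C/C=C/C2(C)C)cc1
F6 | step 8 | (1Z,3R)-1-[(2S,4R)-2-(4-methoxyphenyl)-5,5-dimethyl-1,3-dioxan-4-yl]-2-methylhexa-1,5-dien-3-ol | C=CC[C@@H](O)/C(C)=C\[C@H]1O[C@@H](c2ccc(OC)cc2)OCC1(C)C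
F7 | step 8 | tert-butyldimethylsilyl ether of F6 | C=CC[C@@H](O[Si](C)(C)C(C)(C)C)/C(C)=C\[C@H]1O[C@@H](c2ccc(OC)cc2)OCC1(C)C
F8 | step 4 | (2S,4R)-4-[(1Z)-2-iodoprop-1-en-1-yl]-2-(4-methoxyphenyl)-5,5-dimethyl-1,3-dioxane | I/C(C)=C\[C@H]1O[C@@H](c2ccc(OC)cc2)OCC1(C)C
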